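**Plan**

Retrosynthetic cuts, in order: the C8–CH2 bond of the prenyl chain (traced back to a 5-O-prenyl ether through two [3,3] shifts); O1–C2 and C3–C4 of ring C together; the two acyl bonds of the pyranone (C4'–C5' and C2'–O1'); the ring A–C3' bond (aryl bromide plus malonate).
Enabling feature: ring C is a hidden cycloadduct. C4, C4a, C8a and O1 are the heterodiene of an ortho-quinone methide once C4 carries a methoxy group and positive charge beside the ring A phenol, and the C2–C3 edge with its phenyl group is the alkene styrene.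
Forward order: ring A is purchased, the pyranone ring is grown on it, ring C closes in the cycloaddition, C4 is oxidised to the ketone, and the prenyl chain is attached last.
Stereochemistry: C2 (S) is the only stereocentre of the target and is set by a confined chiral Brønsted acid in the cycloaddition. The extra C4 centre vanishes on oxidation, and all later steps are neutral, acidic or only weakly basic so that ring C stays closed.

Key step: step 9

Remark: the aryl–pyranone axis bears four ortho substituents, but the target notation defines no axial configuration, so the axis is taken as equilibrating and slowly interconverting rotamers of intermediates are carried on together.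
Remark: the sense of induction of the chiral acid cannot be derived from precedent, so the antipode (from (R)- or (S)-BINOL) that delivers 2S is selected in a test run.

**Step 1**
Reactants: 1 4-bromo-3,5-dimethoxyphenol
Product: 2 5-(benzyloxy)-2-bromo-1,3-dimethoxybenzene
Conditions: BnBr, K2CO3, DMF, rt
Reagents that add atoms: benzyl bromide, BrCc1ccccc1
Why: Williamson etherification of the single free phenol; the benzyl ether shields the oxygen that will become O1 through the basic, acylating and alkylating steps and can later be removed by hydrogenolysis beside methyl ethers.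

**Step 2**
Reactants: 2 5-(benzyloxy)-2-bromo-1,3-dimethoxybenzene; 3 diethyl malonate
Product: 4 diethyl 2-[4-(benzyloxy)-2,6-dimethoxyphenyl]malonate
Conditions: Pd(OAc)2 (3 mol %), P(t-Bu)3·HBF4 (6 mol %), K3PO4, toluene, 100 °C
Reagents that add atoms: none
Why: Palladium-catalysed malonate α-arylation (Buchwald–Hartwig-type enolate coupling), in which the bulky electron-rich phosphine lets zerovalent palladium insert into the hindered, electron-rich C–Br bond and forces reductive elimination, as established for ortho,ortho'-disubstituted aryl bromides.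

**Step 3**
Reactants: 4 diethyl 2-[4-(benzyloxy)-2,6-dimethoxyphenyl]malonate
Product: 5 2-[4-(benzyloxy)-2,6-dimethoxyphenyl]malonic acid
Conditions: KOH, EtOH/H2O, 60 °C; then 1 M HCl, 0 °C
Reagents that add atoms: potassium hydroxide, [K+].[OH-]
Why: Standard saponification of a malonic diester, with acidification in the cold so that the arylmalonic acid is collected before it can decarboxylate.

**Step 4**
Reactants: 6 3-pentanone
Product: 7 trimethyl(pent-2-en-3-yloxy)silane (E/Z mixture)
Conditions: TMSOTf, Et3N, Et2O, 0 °C
Reagents that add atoms: trimethylsilyl triflate, C[Si](C)(C)OS(=O)(=O)C(F)(F)F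
Why: Soft enolisation and O-silylation of a symmetrical ketone, so only one constitutional silyl enol ether can form, and its E/Z composition is irrelevant because that carbon becomes sp2 C5' of the pyranone.

**Step 5**
Reactants: 5 2-[4-(benzyloxy)-2,6-dimethoxyphenyl]malonic acid; 7 trimethyl(pent-2-en-3-yloxy)silane
Product: 9 3-[4-(benzyloxy)-2,6-dimethoxyphenyl]-6-ethyl-4-hydroxy-5-methylpyran-2-one, via arylmalonyl dichloride 8 (not isolated)
Conditions: (COCl)2 (2.1 equiv), DMF (cat.), CH2Cl2, 0 °C, evaporate; then 7, Et2O, −78 °C to rt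
Reagents that add atoms: oxalyl chloride, O=C(Cl)C(=O)Cl (supplies the chlorine of 8 only; nothing of it remains in 9)
Why: Effenberger-type pyranone synthesis, in which the silyl enol ether is C-acylated by one acyl chloride and the enol oxygen of the resulting 1,3-diketone closes onto the second, a sequence known for substituted malonyl dichlorides and for 2,6-disubstituted aryl(chlorocarbonyl)ketenes.

**Step 6**
Reactants: 9 3-[4-(benzyloxy)-2,6-dimethoxyphenyl]-6-ethyl-4-hydroxy-5-methylpyran-2-one
Product: 10 3-[4-(benzyloxy)-2,6-dimethoxyphenyl]-6-ethyl-4-methoxy-5-methylpyran-2-one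
Conditions: Me2SO4, K2CO3, acetone, reflux
Reagents that add atoms: dimethyl sulfate, COS(=O)(=O)OC
Why: O-alkylation of the vinylogous acid with a hard electrophile gives the 4-methoxy-2-pyranone (C3' is fully substituted, so C-methylation does not compete) and removes the acidic, nucleophilic enol before the acid-catalysed key step.

**Step 7**
Reactants: 10 3-[4-(benzyloxy)-2,6-dimethoxyphenyl]-6-ethyl-4-methoxy-5-methylpyran-2-one
Product: 11 6-ethyl-3-(4-hydroxy-2,6-dimethoxyphenyl)-4-methoxy-5-methylpyran-2-one
Conditions: H2 (1 atm), Pd/C (10 %), EtOAc/MeOH, rt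
Reagents that add atoms: none
Why: Catalytic hydrogenolysis of an aryl benzyl ether under mild conditions that leave the fully substituted pyranone and the methyl ethers untouched.

**Step 8**
Reactants: 11 6-ethyl-3-(4-hydroxy-2,6-dimethoxyphenyl)-4-methoxy-5-methylpyran-2-one
Product: 12 6-ethyl-3-(3-formyl-4-hydroxy-2,6-dimethoxyphenyl)-4-methoxy-5-methylpyran-2-one
Conditions: MgCl2, Et3N, (CH2O)n, MeCN, reflux; then 1 M HCl
Reagents that add atoms: paraformaldehyde (as formaldehyde), C=O
Why: Casnati–Skattebøl ortho-formylation, in which the magnesium phenoxide delivers formaldehyde only ortho to the hydroxyl and a second formaldehyde oxidises the benzylic alkoxide; the para position is occupied and both ortho positions are equivalent, so a single salicylaldehyde should result.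

**Step 9**
Reactants: 12 6-ethyl-3-(3-formyl-4-hydroxy-2,6-dimethoxyphenyl)-4-methoxy-5-methylpyran-2-one; 13 styrene; 14 trimethyl orthoformate
Product: 17 6-ethyl-4-methoxy-5-methyl-3-[(2S,4S)-4,5,7-trimethoxy-2-phenylchroman-6-yl]pyran-2-one (2,4-cis), via dimethyl acetal 15 (not isolated), via methoxy ortho-quinone methide 16 (not isolated)
Conditions: IDPi acid (BINOL-derived N-triflyl imidodiphosphorimidate with 3,3'-aryl groups, antipode giving 2S, 5 mol %), 13 (5 equiv), 14 (1.5 equiv), 5 Å MS, toluene, 0 °C
Reagents that add atoms: none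
Why: Proposed new method: the acid and 14 convert the aldehyde into acetal 15, and loss of methanol, pushed by the ortho hydroxyl, gives the methoxy-substituted ortho-quinone methide 16, best seen as a phenol-stabilised oxocarbenium ion paired with the chiral anion. Styrene then adds in an asynchronous inverse-electron-demand (4+2) cycloaddition in which its CH2 terminus attacks C4 and its benzylic carbon is captured by the ring A oxygen, so ring C closes intermolecularly with C3–C4 and O1–C2 made in one event (at the stepwise limit by six-membered collapse of the phenol oxygen onto the benzylic cation), driven by the regained aromaticity of ring A. The closest known reaction types are the achiral acid-catalysed three-component union of salicylaldehydes, orthoformates and styrenes to racemic 2,4-cis-4-alkoxy-2-arylchromans and the control of ortho-quinone methide cycloadditions with tethered or more electron-rich alkenes by confined chiral Brønsted acids, and their combination with plain styrene is what is new. C2 is under catalyst control, because the pocket of the anion leaves one face of the bound heterodiene open and orients the phenyl group, while C4 follows by relative (endo) control to give the 2,4-cis adduct and is erased in step 10. Regioselectivity comes from the matched polarity of the partners, and the choice of O1 is secured by the substrate, since O5, O7 and the pyranone enol oxygen are methyl ethers and only the hydroxyl para to the pyranone is free. Excess styrene, the narrow pocket and sieves that take up methanol should favour styrene over attack by C8 of a second ring A, over styrene oligomerisation and over re-ionisation at C4, and the cis adduct is purified before oxidation so that a trans isomer of possibly opposite C2 configuration cannot lower the enantiomeric purity.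

**Step 10**
Reactants: 17 6-ethyl-4-methoxy-5-methyl-3-[(2S,4S)-4,5,7-trimethoxy-2-phenylchroman-6-yl]pyran-2-one
Product: 18 3-[(2S)-5,7-dimethoxy-4-oxo-2-phenylchroman-6-yl]-6-ethyl-4-methoxy-5-methylpyran-2-one
Conditions: DDQ (1.5 equiv), CH2Cl2/H2O 10:1, 0 °C to rt
Reagents that add atoms: water, O
Why: Oxidative cleavage of an electron-rich benzylic methyl ether, the reaction type of p-methoxybenzyl ether removal and of the DDQ functionalisation of C4 in 5,7-dialkoxyflavans: hydride loss from C4 gives the donor-stabilised oxocarbenium ion, water adds and the hemiketal loses methanol, while C2–H next to a plain phenyl ring is not attacked, so the 2S centre is kept.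

**Step 11**
Reactants: 18 3-[(2S)-5,7-dimethoxy-4-oxo-2-phenylchroman-6-yl]-6-ethyl-4-methoxy-5-methylpyran-2-one
Product: 19 3-[(2S)-5,7-dihydroxy-4-oxo-2-phenylchroman-6-yl]-6-ethyl-4-hydroxy-5-methylpyran-2-one
Conditions: BBr3 (6 equiv), CH2Cl2, −78 to 0 °C; then ice/H2O
Reagents that add atoms: none
Why: Lewis acid ether cleavage of the two aryl methyl ethers and the vinylogous methyl ester; O1 is a poorly basic vinylogous ester oxygen and C2 bears only an unactivated phenyl group, so at low temperature the C2–O1 bond and with it the 2S configuration should persist, to be checked by chiral HPLC.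

**Step 12**
Reactants: 19 3-[(2S)-5,7-dihydroxy-4-oxo-2-phenylchroman-6-yl]-6-ethyl-4-hydroxy-5-methylpyran-2-one
Product: 20 6-ethyl-3-[(2S)-5-hydroxy-7-(methoxymethoxy)-4-oxo-2-phenylchroman-6-yl]-4-(methoxymethoxy)-5-methylpyran-2-one
Conditions: MOMCl (2.2 equiv), i-Pr2NEt, CH2Cl2, 0 °C
Reagents that add atoms: chloromethyl methyl ether, COCCl
Why: Selective O-alkylation in which the acidic pyranone enol and the 7-hydroxyl react while the 5-hydroxyl, held in a hydrogen bond to the C4 carbonyl, stays free, the usual pattern of 5,7-dihydroxyflavanones, and the weak amine base at 0 °C should not open ring C.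

**Step 13**
Reactants: 20 6-ethyl-3-[(2S)-5-hydroxy-7-(methoxymethoxy)-4-oxo-2-phenylchroman-6-yl]-4-(methoxymethoxy)-5-methylpyran-2-one; 21 3-methylbut-2-en-1-ol
Product: 22 6-ethyl-4-(methoxymethoxy)-3-[(2S)-7-(methoxymethoxy)-5-(3-methylbut-2-enyloxy)-4-oxo-2-phenylchroman-6-yl]-5-methylpyran-2-one
Conditions: PPh3, DIAD, THF, 0 °C to rt
Reagents that add atoms: none
Why: Mitsunobu etherification of the chelated 5-hydroxyl under essentially neutral conditions, the established entry to 5-O-prenylflavanones without retro-oxa-Michael opening of ring C.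

**Step 14**
Reactants: 22 6-ethyl-4-(methoxymethoxy)-3-[(2S)-7-(methoxymethoxy)-5-(3-methylbut-2-enyloxy)-4-oxo-2-phenylchroman-6-yl]-5-methylpyran-2-one
Product: 24 6-ethyl-3-[(2S)-5-hydroxy-7-(methoxymethoxy)-8-(3-methylbut-2-enyl)-4-oxo-2-phenylchroman-6-yl]-4-(methoxymethoxy)-5-methylpyran-2-one, via C6 dienone 23 (not isolated)
Conditions: Eu(fod)3 (10 mol %), CHCl3, 60 °C
Reagents that add atoms: none
Why: Lewis acid-catalysed para-Claisen–Cope rearrangement known for 5-O-prenylflavanones: europium chelated between O5 and the C4 carbonyl triggers the [3,3] shift to C6, and because C6 carries the pyranone the dienone cannot tautomerise and passes the chain on by a second [3,3] shift to C8, the only free ring A carbon, which restores the normal prenyl connectivity and the phenol.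

**Step 15**
Reactants: 24 6-ethyl-3-[(2S)-5-hydroxy-7-(methoxymethoxy)-8-(3-methylbut-2-enyl)-4-oxo-2-phenylchroman-6-yl]-4-(methoxymethoxy)-5-methylpyran-2-one
Product: 25 3-[(2S)-5,7-dihydroxy-8-(3-methylbut-2-enyl)-4-oxo-2-phenylchroman-6-yl]-6-ethyl-4-hydroxy-5-methylpyran-2-one (CNP0482269.1)
Conditions: 3 M HCl (aq), MeOH, 40 °C
Reagents that add atoms: none
Why: Acid-catalysed acetal cleavage of the aryl and the vinylogous-ester methoxymethyl groups, a standard last step for prenylated flavanones; acid, unlike base, should not racemise C2, and a short exposure keeps the 7-hydroxyl from adding to the prenyl double bond.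

**Compound list**

1 | 4-bromo-3,5-dimethoxyphenol | COc1cc(O)cc(OC)c1Br | starting material
2 | 5-(benzyloxy)-2-bromo-1,3-dimethoxybenzene | COc1cc(OCc2ccccc2)cc(OC)c1Br | intermediate
3 | diethyl malonate | CCOC(=O)CC(=O)OCC | starting material
4 | diethyl 2-[4-(benzyloxy)-2,6-dimethoxyphenyl]malonate | CCOC(=O)C(C(=O)OCC)c1c(OC)cc(OCc2ccccc2)cc1OC | intermediate
5 | 2-[4-(benzyloxy)-2,6-dimethoxyphenyl]malonic acid | OC(=O)C(C(=O)O)c1c(OC)cc(OCc2ccccc2)cc1OC | intermediate
6 | 3-pentanone | CCC(=O)CC | starting material
7 | trimethyl(pent-2-en-3-yloxy)silane (E/Z mixture) | CC=C(CC)O[Si](C)(C)C | intermediate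
8 | 2-[4-(benzyloxy)-2,6-dimethoxyphenyl]malonyl dichloride (formed in the flask) | O=C(Cl)C(C(=O)Cl)c1c(OC)cc(OCc2ccccc2)cc1OC | intermediate
9 | 3-[4-(benzyloxy)-2,6-dimethoxyphenyl]-6-ethyl-4-hydroxy-5-methylpyran-2-one | CCc1oc(=O)c(-c2c(OC)cc(OCc3ccccc3)cc2OC)c(O)c1C | intermediate
10 | 3-[4-(benzyloxy)-2,6-dimethoxyphenyl]-6-ethyl-4-methoxy-5-methylpyran-2-one | CCc1oc(=O)c(-c2c(OC)cc(OCc3ccccc3)cc2OC)c(OC)c1C | intermediate
11 | 6-ethyl-3-(4-hydroxy-2,6-dimethoxyphenyl)-4-methoxy-5-methylpyran-2-one | CCc1oc(=O)c(-c2c(OC)cc(O)cc2OC)c(OC)c1C | intermediate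
12 | 6-ethyl-3-(3-formyl-4-hydroxy-2,6-dimethoxyphenyl)-4-methoxy-5-methylpyran-2-one | CCc1oc(=O)c(-c2c(OC)cc(O)c(C=O)c2OC)c(OC)c1C | intermediate
13 | styrene | C=Cc1ccccc1 | starting material
14 | trimethyl orthoformate | COC(OC)OC | starting material
15 | 3-[3-(dimethoxymethyl)-4-hydroxy-2,6-dimethoxyphenyl]-6-ethyl-4-methoxy-5-methylpyran-2-one (formed in the flask) | CCc1oc(=O)c(-c2c(OC)cc(O)c(C(OC)OC)c2OC)c(OC)c1C | intermediate
16 | 6-ethyl-4-methoxy-3-[2,6-dimethoxy-3-(methoxymethylidene)-4-oxocyclohexa-1,5-dien-1-yl]-5-methylpyran-2-one (drawn neutral; under the acid its O-protonated oxocarbenium form paired with the chiral anion; formed in the flask) | CCc1oc(=O)c(C2=C(OC)C(=COC)C(=O)C=C2OC)c(OC)c1C | intermediate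
17 | 6-ethyl-4-methoxy-5-methyl-3-[(2S,4S)-4,5,7-trimethoxy-2-phenylchroman-6-yl]pyran-2-one (2,4-cis) | CCc1oc(=O)c(-c2c(OC)cc3c(c2OC)[C@@H](OC)C[C@@H](c2ccccc2)O3)c(OC)c1C | intermediate
18 | 3-[(2S)-5,7-dimethoxy-4-oxo-2-phenylchroman-6-yl]-6-ethyl-4-methoxy-5-methylpyran-2-one | CCc1oc(=O)c(-c2c(OC)cc3c(c2OC)C(=O)C[C@@H](c2ccccc2)O3)c(OC)c1C | intermediate
19 | 3-[(2S)-5,7-dihydroxy-4-oxo-2-phenylchroman-6-yl]-6-ethyl-4-hydroxy-5-methylpyran-2-one | CCc1oc(=O)c(-c2c(O)cc3c(c2O)C(=O)C[C@@H](c2ccccc2)O3)c(O)c1C | intermediate
20 | 6-ethyl-3-[(2S)-5-hydroxy-7-(methoxymethoxy)-4-oxo-2-phenylchroman-6-yl]-4-(methoxymethoxy)-5-methylpyran-2-one | CCc1oc(=O)c(-c2c(OCOC)cc3c(c2O)C(=O)C[C@@H](c2ccccc2)O3)c(OCOC)c1C | intermediate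
21 | 3-methylbut-2-en-1-ol | CC(C)=CCO | starting material
22 | 6-ethyl-4-(methoxymethoxy)-3-[(2S)-7-(methoxymethoxy)-5-(3-methylbut-2-enyloxy)-4-oxo-2-phenylchroman-6-yl]-5-methylpyran-2-one | CCc1oc(=O)c(-c2c(OCOC)cc3c(c2OCC=C(C)C)C(=O)C[C@@H](c2ccccc2)O3)c(OCOC)c1C | intermediate
23 | (2S)-6-[6-ethyl-4-(methoxymethoxy)-5-methyl-2-oxopyran-3-yl]-7-(methoxymethoxy)-6-(2-methylbut-3-en-2-yl)-2-phenyl-2,3-dihydrochromene-4,5(6H)-dione (either configuration at the transient C6; formed in the flask) | CCc1oc(=O)c(C2(C(C)(C)C=C)C(OCOC)=CC3=C(C2=O)C(=O)C[C@@H](c2ccccc2)O3)c(OCOC)c1C | intermediate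
24 | 6-ethyl-3-[(2S)-5-hydroxy-7-(methoxymethoxy)-8-(3-methylbut-2-enyl)-4-oxo-2-phenylchroman-6-yl]-4-(methoxymethoxy)-5-methylpyran-2-one | CCc1oc(=O)c(-c2c(OCOC)c(CC=C(C)C)c3c(c2O)C(=O)C[C@@H](c2ccccc2)O3)c(OCOC)c1C | intermediate
25 | 3-[(2S)-5,7-dihydroxy-8-(3-methylbut-2-enyl)-4-oxo-2-phenylchroman-6-yl]-6-ethyl-4-hydroxy-5-methylpyran-2-one | CCc1oc(=O)c(-c2c(O)c(CC=C(C)C)c3c(c2O)C(=O)C[C@@H](c2ccccc2)O3)c(O)c1C | target

**Step count**

Total step count: 15. Longest linear sequence: 14 (steps 1–3 and 5–15, from 1).

**Steps most likely to fail**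

First, step 9. What may go wrong:
- sluggish addition of a weak π-nucleophile to a strongly donor-stabilised cation
- capture of that cation by C8 of a second ring A (flavan-type self-condensation)
- acid-induced oligomerisation of styrene
- poor facial selectivity at C2

The fallback uses known chemistry only. It leaves the route at phenol 11 and returns at flavanone 18. C-acetylation ortho to the hydroxyl (Ac2O, BF3·OEt2, warm) should give 3-(3-acetyl-4-hydroxy-2,6-dimethoxyphenyl)-6-ethyl-4-methoxy-5-methylpyran-2-one F1. Condensation with N,N-dimethylformamide dimethyl acetal (toluene, 100 °C) should give 3-{3-[(E)-3-(dimethylamino)prop-2-enoyl]-4-hydroxy-2,6-dimethoxyphenyl}-6-ethyl-4-methoxy-5-methylpyran-2-one F2. Acid-induced ring closure (HCl, CH2Cl2) should give 6-(6-ethyl-4-methoxy-5-methyl-2-oxopyran-3-yl)-5,7-dimethoxychromen-4-one F3. Enantioselective conjugate addition of phenylboronic acid to this chromone then sets C2 and gives 18. Conditions: Pd(OCOCF3)2, the t-BuPyOx antipode that gives 2S, NH4PF6, H2O, ClCH2CH2Cl, 60 °C.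

Second, step 14. The first [3,3] shift must create a quaternary C6 next to a quaternary CMe2 carbon and may stall. Alternatively the Lewis acid may simply ionise the allylic ether, with loss of the prenyl group. The fallback leaves at triol 19 and returns directly at target 25, skipping steps 12–15. It is a Friedel–Crafts nuclear prenylation with 2-methylbut-3-en-2-ol and BF3·OEt2 in dioxane at rt, a reaction known for 5,7-dihydroxyflavanones. Here it is regiochemically forced because C8 is the only unsubstituted ring A carbon, and the acidic medium does not endanger C2. New compounds on this path: none F0.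

Third, step 5. What may go wrong:
- decarboxylation of the diacid during activation
- acylation of the electron-rich ring by the chlorinating agent
- ketene formation and self-condensation ahead of the reaction with the enol ether

The fallback builds the pyranone first and makes the aryl–pyranone bond by cross-coupling. It leaves at 2 and 7 and returns at 10, bypassing steps 2, 3, 5 and 6.
- Pyranone partner: enol ether 7 with malonyl dichloride (Et2O, −78 °C to rt) should give 6-ethyl-4-hydroxy-5-methylpyran-2-one F4. NBS should give 3-bromo-6-ethyl-4-hydroxy-5-methylpyran-2-one F5. Me2SO4/K2CO3 should give 3-bromo-6-ethyl-4-methoxy-5-methylpyran-2-one F6.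
- Aryl partner: bromide 2 is converted by n-BuLi, B(Oi-Pr)3 and mild acid into [4-(benzyloxy)-2,6-dimethoxyphenyl]boronic acid F7.
- Union: Suzuki–Miyaura coupling of the two (Pd(OAc)2, SPhos, K3PO4, toluene/H2O, 80 °C) gives 10.

**Further compounds**

F1 | step 9 | 3-(3-acetyl-4-hydroxy-2,6-dimethoxyphenyl)-6-ethyl-4-methoxy-5-methylpyran-2-one | CCc1oc(=O)c(-c2c(OC)cc(O)c(C(C)=O)c2OC)c(OC)c1C
F2 | step 9 | 3-{3-[(E)-3-(dimethylamino)prop-2-enoyl]-4-hydroxy-2,6-dimethoxyphenyl}-6-ethyl-4-methoxy-5-methylpyran-2-one | CCc1oc(=O)c(-c2c(OC)cc(O)c(C(=O)/C=C/N(C)C)c2OC)c(OC)c1C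
F3 | step 9 | 6-(6-ethyl-4-methoxy-5-methyl-2-oxopyran-3-yl)-5,7-dimethoxychromen-4-one | CCc1oc(=O)c(-c2c(OC)cc3occc(=O)c3c2OC)c(OC)c1C
F0 | step 14 | none | none
F4 | step 5 | 6-ethyl-4-hydroxy-5-methylpyran-2-one | CCc1oc(=O)cc(O)c1C
F5 | step 5 | 3-bromo-6-ethyl-4-hydroxy-5-methylpyran-2-one | CCc1oc(=O)c(Br)c(O)c1C
F6 | step 5 | 3-bromo-6-ethyl-4-methoxy-5-methylpyran-2-one | CCc1oc(=O)c(Br)c(OC)c1C
F7 | step 5 | [4-(benzyloxy)-2,6-dimethoxyphenyl]boronic acid | COc1cc(OCc2ccccc2)cc(OC)c1B(O)O
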